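Late in both earlier runs, what matters is the fraction of the charge still unreacted. At 6.00 min, gamma keeps 47.5 % and epsilon 49.7 %, although epsilon's charge is 2.24 times gamma's.

| setting | gamma | epsilon | east | north-east |
|---|---|---|---|---|
| starting material | 0.17 M | 0.38 M | 0.25 M | 0.25 M |
| gas phase | 12 mM (held) | 12 mM (held) | 12 mM (held) | 12 mM (held) |
| remark | run made earlier | run made earlier |  |  |
| time |  |  | 10 min | 5.0 min |

| run | time / min | side product A / % | starting material / % | target / % | side product B / % |
|---|---|---|---|---|---|
| gamma | 0.417 | 3.9 | 94.7 | 0 | 0 |
| gamma | 1.33 | 11.1 | 83.9 | 4.4 | 2.0 |
| gamma | 2.00 | 16.9 | 77.5 | 6.4 | 0.2 |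
| gamma | 3.00 | 22.8 | 66.4 | 8.4 | 0 |
| gamma | 5.00 | 35.1 | 54.1 | 10.3 | 0 |
| gamma | 6.00 | 43.0 | 47.5 | 11.7 | 0.9 |
| epsilon | 0.417 | 2.4 | 95.6 | 1.7 | 0.5 |
| epsilon | 1.33 | 12.8 | 85.0 | 1.6 | 0 |
| epsilon | 2.00 | 16.9 | 79.9 | 3.9 | 0 |
| epsilon | 3.00 | 25.9 | 68.1 | 4.7 | 0 |
| epsilon | 5.00 | 36.0 | 55.7 | 7.6 | 0.3 |
| epsilon | 6.00 | 43.3 | 49.7 | 9.0 | 0.7 |

(scatter of a reading: 1 percentage point)

1. which of these there is most of at the end, counted by the starting material in it, east (starting material / side product B / target / side product A)
2. which of these there is most of at the end, counted by the starting material in it, north-east (starting material / side product B / target / side product A)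
3. final amount of the leader among these, as a percentage of the starting material charged, in east
4. final amount of the leader among these, as a percentage of the starting material charged, in north-east

- in percentages every species weighs as the starting material in it: one side product B counts as two
- the numbers in the tables scatter by 1 percentage point (one standard deviation)
- at the start none of the gas phase is in solution

Pooled over the two runs, the logarithm of one over the fraction left, per minute elapsed, is 0.120 /min. This is the mean loss constant, the first-order constant of a curve replaced by its mean. The error of that replacement shows in the same pooling stopped at 3.00 min, which reads 0.132 /min, more than the reading to 6.00 min. The readings thus bend toward slower loss, so a fraction left reckoned with this constant beyond 6.00 min is more likely too low than too high, and it is an estimate, not a bound.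

For the bench, my own reckoning is this. East should hold 30.0 % of starting material at 10 min, and north-east 54.8 % at 5.0 min. Side product A took 83.9 % of what the two runs consumed (its selectivity), so east should hold 58.7 % of it, more than the starting material. North-east should hold 37.9 %, less than its starting material. The charge needs no touching, since the two fractions lie 2.2 percentage points apart across that change of charge.

The forecast, “The starting material decays first-order”, gives side product A at 57 % in east, below my figure, and starting material at 55 % in north-east.

    starting material + dissolved gas ⇌ target (K = 22.6 /M, k = 0.209 /M/s)
    gas phase ⇌ dissolved gas, rate k2*(csat - [dissolved gas]) (kL = 0.0189 /s)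
    starting material → side product A (k = 0.00162 /s)
    starting material + target → side product B (k = 4.85 × 10⁻⁴ /M/s)

East ends with side product A at 56.5 % and north-east with starting material at 53.8 %. East holds what the constant does not show: dissolved gas climbs from 0.00927 M at 5.00 min to 0.0126 M at 10.0 min, target stands at 10.0 %, and the reckoned fraction left lies 3.0 points below the 33 % in east. North-east read later, at 8.0 min, is reckoned by the mean constant to keep 38.3 %; that neighbour holds 39 %, with side product A ahead at 49.5 %.

The numbers in the tables stem from a simulated flask with made-up constants; scatter was added.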